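**Retrosynthetic overview**
1. The target comes from its methyl ester diacetate by one global saponification that touches no stereocentre.
2. Key disconnection: the dihydrofuran ring is cut at C3–C3a and O1–C2 in one retro-[3+2]. The arene half is used as its o-quinone diazide rather than as a phenol (donor at the ortho carbon). Its dirhodium carbenoid is an α-oxo-cation (enolonium) equivalent, acceptor at C3a. The partner is the donor alkene (E)-3,4-dimethoxycinnamyl acetate.
3. The quinone diazide comes from an aminocatechol cinnamate, made from 3,4-dihydroxy-5-nitrobenzaldehyde and monomethyl malonate.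
4. The cinnamyl acetate comes from 3,4-dimethoxystyrene and cis-1,4-diacetoxybut-2-ene by cross metathesis.
5. Ring order: both benzene rings are bought. The dihydrofuran ring is the only ring made, in the key step, which sets C3 (catalyst) and C2 (trans closure).

Assumption: there is no direct precedent for the sense of induction of Rh2(S-TCPTTL)4 in Step 5. It is taken to give the (2R,3S) series and is checked on the first run (chiral HPLC, CD). If it is the opposite, Rh2(R-TCPTTL)4 is used and nothing else changes. Benzofuran numbering of the target (O1, C2, C3, C3a, C4 to C7, C7a) is used for all intermediates.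

**Step 1**
Reactants: 1 3,4-dihydroxy-5-nitrobenzaldehyde; 2 monomethyl malonate (3-methoxy-3-oxopropanoic acid)
Product: 3 methyl (E)-3-(3,4-dihydroxy-5-nitrophenyl)prop-2-enoate
Conditions: 2 (2.5 equiv), piperidine (0.2 equiv), pyridine, 90 °C, 5 h
Reagents that add atoms: none
Why: Knoevenagel–Doebner condensation with a malonic half-ester; amine-catalysed condensation at the nitro-activated aldehyde and decarboxylative elimination give only the (E)-cinnamate, and the free nitrocatechol needs no protection.

**Step 2**
Reactants: 3 methyl (E)-3-(3,4-dihydroxy-5-nitrophenyl)prop-2-enoate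
Product: 4 methyl (E)-3-(3-amino-4,5-dihydroxyphenyl)prop-2-enoate
Conditions: Na2S2O4 (4 equiv), THF/H2O, 45 °C, N2; extract at pH 6, use at once
Reagents that add atoms: none
Why: Dithionite reduction of a nitroarene takes NO2 to NH2 without touching the cinnamate C=C or the ester, and the metal-free reducing medium neither chelates nor oxidises the aminocatechol.

**Step 3**
Reactants: 4 methyl (E)-3-(3-amino-4,5-dihydroxyphenyl)prop-2-enoate
Product: 6 methyl (E)-3-(5-acetoxy-3-diazo-4-oxocyclohexa-1,5-dien-1-yl)prop-2-enoate, via hydroxy quinone diazide 5 (not isolated)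
Conditions: t-BuONO (1.2 equiv), TFA (cat.), MeCN, 0 °C, dark; then pyridine (3 equiv), Ac2O (1.5 equiv), 0 °C to rt (diazo compound: shield, keep cold and dark)
Reagents that add atoms: tert-butyl nitrite CC(C)(C)ON=O; acetic anhydride CC(=O)OC(C)=O
Why: Diazotisation of an o-aminophenol; the diazonium ion loses the acidic ortho O–H proton to give the neutral o-quinone diazide, and Ac2O caps the single remaining OH (O7) so that no O–H bond can intercept the carbenoid later.

**Step 4**
Reactants: 7 3,4-dimethoxystyrene; 8 (Z)-but-2-ene-1,4-diyl diacetate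
Product: 9 (E)-3-(3,4-dimethoxyphenyl)prop-2-en-1-yl acetate
Conditions: 8 (2 equiv), second-generation Hoveyda–Grubbs catalyst (2 mol %), CH2Cl2, 40 °C
Reagents that add atoms: none
Why: Olefin cross metathesis of a styrene that homodimerises slowly with a symmetrical allylic diacetate gives the thermodynamically preferred (E)-cinnamyl acetate.

**Step 5**
Reactants: 6 methyl (E)-3-(5-acetoxy-3-diazo-4-oxocyclohexa-1,5-dien-1-yl)prop-2-enoate; 9 (E)-3-(3,4-dimethoxyphenyl)prop-2-en-1-yl acetate
Product: 12 methyl (E)-3-[(2R,3S)-7-acetoxy-3-(acetoxymethyl)-2-(3,4-dimethoxyphenyl)-2,3-dihydro-1-benzofuran-5-yl]prop-2-enoate, via rhodium carbenoid 10 (not isolated), via benzylic zwitterion 11 (not isolated)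
Conditions: Rh2(S-TCPTTL)4 (dirhodium tetrakis[N-tetrachlorophthaloyl-(S)-tert-leucinate], 1 mol %), 9 (2 equiv), 4 Å MS, PhCF3, 40 °C, 6 added over 4 h, dark; recrystallise to raise ee
Reagents that add atoms: none
Why: Proposed new method: 6 is the α-diazo ketone of the keto tautomer of the phenol, so loss of N2 on dirhodium gives carbenoid 10, an enolonium (α-oxo cation) equivalent in which C3a, normally the donor ortho carbon of a phenol, becomes an acceptor driven by the aromatisation it regains. The β-carbon of electron-rich styrene 9, also a natural donor, attacks it inside the chiral carboxylate pocket (C3–C3a bond, C3 set by the catalyst), and positive charge builds at the 3,4-dimethoxybenzylic carbon. The phenoxide oxygen of zwitterion 11 then closes on that carbon anti to CH2OAc (O1–C2 bond); a concerted suprafacial addition to the E-alkene would equally give the trans (2R,3S) product. The closest known reaction types are the achiral dirhodium-catalysed formal [3+2] cycloadditions of diazonaphthoquinones and 2-diazo-1,3-diketones with styrenes and enol ethers, and the enantioselective cyclopropanation of styrenes by acceptor-substituted diazo compounds with phthalimido-tert-leucinate dirhodium catalysts. What is new is the monocyclic quinone diazide, the 1,2-disubstituted styrene and the asymmetric induction.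

**Step 6**
Reactants: 12 methyl (E)-3-[(2R,3S)-7-acetoxy-3-(acetoxymethyl)-2-(3,4-dimethoxyphenyl)-2,3-dihydro-1-benzofuran-5-yl]prop-2-enoate
Product: 13 (E)-3-[(2R,3S)-2-(3,4-dimethoxyphenyl)-7-hydroxy-3-(hydroxymethyl)-2,3-dihydro-1-benzofuran-5-yl]prop-2-enoic acid
Conditions: LiOH (6 equiv), THF/MeOH/H2O, rt, N2; then 1 M HCl, 0 °C, pH 3
Reagents that add atoms: lithium hydroxide [Li+].[OH-]
Why: Saponification cleaves the aryl acetate, the primary acetate and the methyl cinnamate in one operation; neither C2 nor C3 carries a carbonyl group, so there is no acidic C–H and both stereocentres and the E-alkene are untouched.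

**Compound list**
1 | 3,4-dihydroxy-5-nitrobenzaldehyde | O=Cc1cc(O)c(O)c([N+](=O)[O-])c1 | starting material
2 | monomethyl malonate (3-methoxy-3-oxopropanoic acid) | COC(=O)CC(=O)O | starting material
3 | methyl (E)-3-(3,4-dihydroxy-5-nitrophenyl)prop-2-enoate | COC(=O)/C=C/c1cc(O)c(O)c([N+](=O)[O-])c1 | intermediate
4 | methyl (E)-3-(3-amino-4,5-dihydroxyphenyl)prop-2-enoate | COC(=O)/C=C/c1cc(O)c(O)c(N)c1 | intermediate
5 | methyl (E)-3-(3-diazo-5-hydroxy-4-oxocyclohexa-1,5-dien-1-yl)prop-2-enoate (hydroxy quinone diazide) | COC(=O)/C=C/C1=CC(=[N+]=[N-])C(=O)C(O)=C1 | intermediate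
6 | methyl (E)-3-(5-acetoxy-3-diazo-4-oxocyclohexa-1,5-dien-1-yl)prop-2-enoate (acetoxy quinone diazide) | COC(=O)/C=C/C1=CC(=[N+]=[N-])C(=O)C(OC(C)=O)=C1 | intermediate
7 | 3,4-dimethoxystyrene | C=Cc1ccc(OC)c(OC)c1 | starting material
8 | (Z)-but-2-ene-1,4-diyl diacetate | CC(=O)OC/C=C\COC(C)=O | starting material
9 | (E)-3-(3,4-dimethoxyphenyl)prop-2-en-1-yl acetate | COc1ccc(/C=C/COC(C)=O)cc1OC | intermediate
10 | rhodium carbenoid at C3a (carboxylate ligands of the catalyst omitted) | COC(=O)/C=C/C1=CC(=[Rh])C(=O)C(OC(C)=O)=C1 | intermediate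
11 | benzylic zwitterion (C3–C3a bond formed, cation at C2, phenoxide at O1) | COc1ccc([CH+][C@H](COC(C)=O)c2cc(/C=C/C(=O)OC)cc(OC(C)=O)c2[O-])cc1OC | intermediate
12 | methyl (E)-3-[(2R,3S)-7-acetoxy-3-(acetoxymethyl)-2-(3,4-dimethoxyphenyl)-2,3-dihydro-1-benzofuran-5-yl]prop-2-enoate | COc1ccc([C@@H]2Oc3c(OC(C)=O)cc(/C=C/C(=O)OC)cc3[C@H]2COC(C)=O)cc1OC | intermediate
13 | (E)-3-[(2R,3S)-2-(3,4-dimethoxyphenyl)-7-hydroxy-3-(hydroxymethyl)-2,3-dihydro-1-benzofuran-5-yl]prop-2-enoic acid | COc1ccc([C@@H]2Oc3c(O)cc(/C=C/C(=O)O)cc3[C@H]2CO)cc1OC | target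

**Step count and risks**
Total step count: 6. Longest linear sequence: 5 (Steps 1, 2, 3, 5, 6); Step 4 is a one-step side branch.

The three steps most likely to fail are Steps 5, 3 and 1.

**Step 5.** The induction on a monocyclic quinone diazide is untested, the trans-disubstituted alkene is a slow partner, and attack on the dimethoxyphenyl ring or a hydride shift in 11 can compete. The fallback runs from 6 and 9 back to 13: it gives up catalyst control and resolves at the acid stage.
- The cycloaddition is run with achiral Rh2(OAc)4. This gives 12 as a racemate with its mirror image methyl (E)-3-[(2S,3R)-7-acetoxy-3-(acetoxymethyl)-2-(3,4-dimethoxyphenyl)-2,3-dihydro-1-benzofuran-5-yl]prop-2-enoate F1.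
- Saponification as in Step 6 gives 13 mixed with (E)-3-[(2S,3R)-2-(3,4-dimethoxyphenyl)-7-hydroxy-3-(hydroxymethyl)-2,3-dihydro-1-benzofuran-5-yl]prop-2-enoic acid F2.
- The free carboxyl group is then used for a classical resolution by fractional crystallisation from ethanol of 1-phenylethylammonium (E)-3-[(2R,3S)-2-(3,4-dimethoxyphenyl)-7-hydroxy-3-(hydroxymethyl)-2,3-dihydro-1-benzofuran-5-yl]prop-2-enoate F3 (amine enantiomer chosen so that the salt of 13 crystallises).
- Acidification of this salt returns 13.

**Step 3.** Nitrite can oxidise the free catechol of 4 besides diazotising it, and 5 may be too labile to acetylate cleanly. The fallback runs from 3 back to 6: it changes the order so that no free catechol ever meets nitrite.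
- 3 is monoacetylated (Ac2O 1.0 equiv, pyridine, 0 °C) to methyl (E)-3-(3-acetoxy-4-hydroxy-5-nitrophenyl)prop-2-enoate F4.
- The acetyl group settles on this oxygen because the other OH is locked in a hydrogen bond to the nitro group and is the better leaving phenoxide, so acyl migration drains to this isomer.
- Zn in AcOH/THF at 0 °C gives methyl (E)-3-(3-acetoxy-5-amino-4-hydroxyphenyl)prop-2-enoate F5. It is kept protonated so that the acetyl group cannot move to nitrogen.
- After filtration, t-BuONO is added to the same acidic solution, which gives 6 directly.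

**Step 1.** The nitrocatecholate formed in pyridine is a sluggish aldehyde, and half-ester 2 decarboxylates in competition. The fallback runs from 1 back to 3: it replaces the condensation by a Wittig olefination on the masked catechol.
- 1 is peracetylated (Ac2O, pyridine) to 5-formyl-3-nitrobenzene-1,2-diyl diacetate F6, which has no acidic OH left to quench a stabilised ylide.
- Ph3P=CHCO2Me in toluene at rt gives methyl (E)-3-(3,4-diacetoxy-5-nitrophenyl)prop-2-enoate F7.
- K2CO3 in MeOH removes both aryl acetates to give 3.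

**Further compounds**
F1 | step 5 | methyl (E)-3-[(2S,3R)-7-acetoxy-3-(acetoxymethyl)-2-(3,4-dimethoxyphenyl)-2,3-dihydro-1-benzofuran-5-yl]prop-2-enoate | COc1ccc([C@H]2Oc3c(OC(C)=O)cc(/C=C/C(=O)OC)cc3[C@@H]2COC(C)=O)cc1OC
F2 | step 5 | (E)-3-[(2S,3R)-2-(3,4-dimethoxyphenyl)-7-hydroxy-3-(hydroxymethyl)-2,3-dihydro-1-benzofuran-5-yl]prop-2-enoic acid | COc1ccc([C@H]2Oc3c(O)cc(/C=C/C(=O)O)cc3[C@@H]2CO)cc1OC
F3 | step 5 | 1-phenylethylammonium (E)-3-[(2R,3S)-2-(3,4-dimethoxyphenyl)-7-hydroxy-3-(hydroxymethyl)-2,3-dihydro-1-benzofuran-5-yl]prop-2-enoate (single amine enantiomer, drawn without its configuration) | COc1ccc([C@@H]2Oc3c(O)cc(/C=C/C(=O)[O-])cc3[C@H]2CO)cc1OC.CC([NH3+])c1ccccc1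
F4 | step 3 | methyl (E)-3-(3-acetoxy-4-hydroxy-5-nitrophenyl)prop-2-enoate | COC(=O)/C=C/c1cc(OC(C)=O)c(O)c([N+](=O)[O-])c1
F5 | step 3 | methyl (E)-3-(3-acetoxy-5-amino-4-hydroxyphenyl)prop-2-enoate | COC(=O)/C=C/c1cc(OC(C)=O)c(O)c(N)c1
F6 | step 1 | 5-formyl-3-nitrobenzene-1,2-diyl diacetate | CC(=O)Oc1cc(C=O)cc([N+](=O)[O-])c1OC(C)=O
F7 | step 1 | methyl (E)-3-(3,4-diacetoxy-5-nitrophenyl)prop-2-enoate | COC(=O)/C=C/c1cc(OC(C)=O)c(OC(C)=O)c([N+](=O)[O-])c1
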